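The partner's half-life of 0.990 s, set against a feed of 25 s, is where I start, because it separates elm from maple, two flasks with the same charges.

in all of them: time 40 s

|  | starting material | partner | remark |
|---|---|---|---|
| elm | 32 mM | 3.00 equiv (fed, over 25 s) | all else is in the flask from the start; the feed brings no volume worth counting |
| birch | 32 mM (fed, over 25 s) | 3.00 equiv | all else is in the flask from the start; the feed brings no volume worth counting |
| maple | 32 mM | 3.00 equiv | everything together at the start |

    partner → decomposed reagent (k1 = 0.70 s⁻¹)
    starting material + partner → target, rate k2*[starting material]*[partner]^0.5 (k2 = 0.38 M⁻⁰·⁵ s⁻¹)
    partner → decomposition product (k3 = 4.9 × 10⁻⁵ s⁻¹)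

* the best flask by amount of target, in percent of the starting material charged; "all alike" if 1.5 percentage points covers them all (elm / birch / maple / all alike)
* amount of target at the end, in percent of the starting material charged, elm
* amount of target at the end, in percent of the starting material charged, birch
* amount of target at the end, in percent of the starting material charged, maple

1. I drop step 3, since 4.9 × 10⁻⁵ s⁻¹ is far below 0.70 s⁻¹. I also leave out the partner taken by the coupling.

2. At a given partner level, the starting material falls pseudo-first-order, so the logarithm of charged over left is 0.38 M⁻⁰·⁵ s⁻¹ times the time-sum of the square root of partner.

3. For a coupling of first order in partner, with first-order loss, the time-sum of partner is the charge over the rate constant, however it enters. That ratio of 1 between the two ways of charging is my zero.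

4. Maple: partner decays from its full charge, so the logarithm is 0.336, which gives 28.6% target. That is above the forecast's range.

5. Elm: partner's lifetime is much shorter than the feed, so partner holds near feed rate over 0.70 s⁻¹, or 5.49 mM. Over the feed, the partner exposure, the logarithm of charged over left, is 0.704, which gives 50.5% target. The square root lifts this above maple by a factor of 2.09.

6. Birch: the partner pulse lasts about 2.86 s, much shorter than the feed. The pulse's share of the feed meets maple's exposure, which gives 3.84%.

7. The forecast names elm, with 49% (45% to 53%) for elm, 3.5% (3% to 4%) for birch and 25% (23% to 27%) for maple, holding that “the half-order coupling favours keeping it dilute”.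

8. The simulation gives elm as best, with 49.2% for elm, 2.92% for birch and 25.0% for maple.

Elm's 50.8% of starting material left reads as an exposure of 0.677, against my 0.704. The neighbour is elm with 12.0 equiv of partner, and its exposure scales with the square root of the charge, to 1.41, which gives 75.5% target. That flask gives 76.7% target and leaves 23.3% of the starting material, which reads as an exposure of 1.46.

The numbers belong to no real substance.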